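**Plan**

1. Numbering is that of the halimane skeleton: ring A = C1–C5 + C10, ring B = C5–C10, C18 = ester carbon on C4, side chain C11–C15 on C9.
2. Retrosynthesis: after O-desilylation, ring A is cut at C1–C2 and C4–C5. The C2 ketone, C3H2 and the C1=C10 bond are what a 3-oxidohexatriene C5=C10–C1=C2(O–)–C3=C4 leaves after 6π closure, and the cis pair C2/C18 on C3=C4 is a ring-opened 3-methylbutenolide. This gives a ring-B enal (C1 = CHO) and the silyloxyfuran of 3-methylfuran-2(5H)-one.
3. The enal is cut at C10–C1 (carbonylation of the enol triflate), the ring-B ketone at C9–C11 (enolate alkylation) and at C8–CH3 (conjugate addition to 2-methylcyclohex-2-enone). The chain iodide comes from the (R)-half ester of 3-methylglutaric acid.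
4. Forward: ring B is bought as the enone, C8 and C9 are set, the chain is joined, C1 is added, and ring A is closed last in one flask (aldol C1–C2, elimination, methoxide opening of the lactone as temporary ring, 6π closure C4–C5). The methoxide ends up as the methyl ester.
5. Stereochemistry: C13 from the chiral pool; C8 from the chiral copper catalyst; C9 by alkylation anti to the C8 methyl; C4 relative to C5 by disrotatory closure of the Z-enoate fixed by the lactone; C5 relative to C9 by closure anti to the pseudoaxial side chain.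

Key step: step 10

Remark: the hand of the phosphoramidite ligand in step 5 is taken to be the one that delivers the 3R adduct, and compounds 1, 6 and 14 are taken as commercial.

**Step 1**
Reactants: 1 (3R)-5-methoxy-3-methyl-5-oxopentanoic acid
Product: 2 methyl (3R)-5-hydroxy-3-methylpentanoate
Conditions: BH3·SMe2, THF, 0 °C to rt; then H2O
Reagents that add atoms: none
Why: Borane reduces the free carboxylic acid much faster than the methyl ester (chemoselective borane reduction), which differentiates the two arms without touching the stereocenter; the crude product is used at once to avoid lactonisation.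

**Step 2**
Reactants: 2 methyl (3R)-5-hydroxy-3-methylpentanoate
Product: 3 methyl (3S)-5-iodo-3-methylpentanoate
Conditions: I2, PPh3, imidazole, CH2Cl2, 0 °C to rt
Reagents that add atoms: iodine, II
Why: Appel-type iodination of the primary alcohol through the alkoxyphosphonium ion (SN2 at a primary carbon) should be clean, and the descriptor changes only because iodine changes the priorities.

**Step 3**
Reactants: 3 methyl (3S)-5-iodo-3-methylpentanoate
Product: 4 (3S)-5-iodo-3-methylpentan-1-ol
Conditions: i-Bu2AlH, CH2Cl2, –78 to 0 °C; aq. potassium sodium tartrate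
Reagents that add atoms: none
Why: Hydride reduction of the ester to the primary alcohol, the primary alkyl iodide being inert to the aluminium hydride at low temperature.

**Step 4**
Reactants: 4 (3S)-5-iodo-3-methylpentan-1-ol
Product: 5 tert-butyl{[(3S)-5-iodo-3-methylpentyl]oxy}dimethylsilane
Conditions: TBSCl, imidazole, CH2Cl2, 0 °C to rt
Reagents that add atoms: tert-butyldimethylsilyl chloride, CC(C)(C)[Si](C)(C)Cl
Why: Standard silylation of a primary alcohol, done promptly so that the iodo alcohol cannot close to a tetrahydropyran.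

**Step 5**
Reactants: 6 2-methylcyclohex-2-en-1-one
Product: 8 trimethyl{[(3R)-2,3-dimethylcyclohex-1-en-1-yl]oxy}silane, via dimethylaluminium enolate 7 (not isolated)
Conditions: AlMe3, copper thiophene-2-carboxylate (2 mol %), BINOL-derived N,N-bis(1-phenylethyl)phosphoramidite (4 mol %), Et2O, –30 °C; then TMSOTf, THF, –30 to 0 °C
Reagents that add atoms: trimethylaluminium, C[Al](C)C; trimethylsilyl trifluoromethanesulfonate, C[Si](C)(C)OS(=O)(=O)C(F)(F)F
Why: Copper-catalysed asymmetric conjugate addition of a methyl group to the enone sets C8 (3R) through the chiral phosphoramidite–copper complex, and O-silylation of the aluminium enolate fixes the tetrasubstituted enol ether regiochemistry for step 6.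

**Step 6**
Reactants: 8 trimethyl{[(3R)-2,3-dimethylcyclohex-1-en-1-yl]oxy}silane, 5 tert-butyl{[(3S)-5-iodo-3-methylpentyl]oxy}dimethylsilane
Product: 10 (2S,3R)-2-{(3R)-5-[(tert-butyldimethylsilyl)oxy]-3-methylpentyl}-2,3-dimethylcyclohexan-1-one, via lithium enolate 9 (not isolated)
Conditions: MeLi, THF, 0 °C to rt; HMPA, then 5, –78 to 0 °C
Reagents that add atoms: none
Why: Regiospecific generation of the lithium enolate from the silyl enol ether and SN2 alkylation with the primary iodide should build the C9 quaternary center; the iodide enters anti to the C8 methyl, which A(1,2) strain holds pseudoaxial in the enolate, so the chain ends trans to that methyl.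

**Step 7**
Reactants: 10 (2S,3R)-2-{(3R)-5-[(tert-butyldimethylsilyl)oxy]-3-methylpentyl}-2,3-dimethylcyclohexan-1-one
Product: 12 (5R,6S)-6-{(3R)-5-[(tert-butyldimethylsilyl)oxy]-3-methylpentyl}-5,6-dimethylcyclohex-1-en-1-yl trifluoromethanesulfonate, via potassium enolate 11 (not isolated)
Conditions: KN(SiMe3)2, THF, –78 °C; PhNTf2, –78 to 0 °C
Reagents that add atoms: N-phenylbis(trifluoromethanesulfonimide), O=S(=O)(N(c1ccccc1)S(=O)(=O)C(F)(F)F)C(F)(F)F
Why: Only C5 carries α-hydrogens, so enolisation and O-triflation (enol triflate formation) can give a single regioisomer with the C5=C10 bond in place.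

**Step 8**
Reactants: 12 (5R,6S)-6-{(3R)-5-[(tert-butyldimethylsilyl)oxy]-3-methylpentyl}-5,6-dimethylcyclohex-1-en-1-yl trifluoromethanesulfonate
Product: 13 (5R,6S)-6-{(3R)-5-[(tert-butyldimethylsilyl)oxy]-3-methylpentyl}-5,6-dimethylcyclohex-1-ene-1-carbaldehyde
Conditions: Pd(OAc)2 (5 mol %), 1,3-bis(diphenylphosphino)propane, CO (1 atm), Et3SiH, Et3N, DMF, 70 °C
Reagents that add atoms: carbon monoxide, [C-]#[O+]
Why: Palladium-catalysed reductive carbonylation (formylation) of an enol triflate (oxidative addition, CO insertion, hydride transfer from the silane) should install C1 as the aldehyde without moving the C5=C10 bond.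

**Step 9**
Reactants: 14 3-methylfuran-2(5H)-one
Product: 15 tert-butyldimethyl[(3-methylfuran-2-yl)oxy]silane
Conditions: TBSOTf, Et3N, CH2Cl2, 0 °C; distillation
Reagents that add atoms: tert-butyldimethylsilyl trifluoromethanesulfonate, CC(C)(C)[Si](C)(C)OS(=O)(=O)C(F)(F)F
Why: Soft enolisation and O-silylation of the butenolide gives the aromatic 2-silyloxyfuran, the usual dienolate equivalent for vinylogous Mukaiyama aldol additions at its C5.

**Step 10**
Reactants: 13 (5R,6S)-6-{(3R)-5-[(tert-butyldimethylsilyl)oxy]-3-methylpentyl}-5,6-dimethylcyclohex-1-ene-1-carbaldehyde, 15 tert-butyldimethyl[(3-methylfuran-2-yl)oxy]silane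
Product: 20 methyl (1S,5S,6R,8aS)-5-{(3R)-5-[(tert-butyldimethylsilyl)oxy]-3-methylpentyl}-1,5,6-trimethyl-3-oxo-1,2,3,5,6,7,8,8a-octahydronaphthalene-1-carboxylate, via silyl aldol adduct 16 (not isolated), via ylidene butenolide 17 (not isolated), via sodium trienolate 18 (not isolated), via sodium cyclohexadienolate 19 (not isolated)
Conditions: TBSOTf (10 mol %), PhMe, –78 °C; DBU, –78 °C to rt; then THF, NaOMe (2.2 equiv), 15-crown-5, –20 to 45 °C; AcOH, –78 °C
Reagents that add atoms: sodium methoxide, [Na+].[O-]C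
Why: Proposed new method: a silyl-triflate-catalysed vinylogous Mukaiyama aldol addition joins C1 of the enal to C5 of the furan (the future C2), DBU-mediated E1cB loss of silanolate gives the (Z)-ylidene butenolide, and methoxide opens this enol lactone at the acyl carbon to the 3-oxidohexatriene C5=C10–C1=C2(O–)–C3=C4(Me)CO2Me (its C1=C2 geometry should equilibrate by proton exchange with the silanol and methanol present), whose thermal disrotatory 6π electrocyclization forms C4–C5 and whose cross-conjugated dienolate is protonated at C3 to the enone. The closest known reaction types are the one-flask silyloxyfuran aldol–elimination route to ylidene butenolides, the alkoxide opening of such enol lactones to (Z)-4-oxo-2-enoates, the thermal 6π closure of 2-silyloxy-1,3,5-hexatrienes and the anionic 6π closures of trienolates that follow carbanion opening of 2-pyranones. Ring A closes in a six-membered 6π mode in which all six ring atoms belong to the triene. C4 is set relative to C5 by orbital symmetry: the lactone delivers the C3=C4 bond with the ester cis to C2 (inside) and ring B holds H-5 inside, so disrotation places CO2Me and H-5 cis, as in the target. C5 is set relative to C9 by approach of C4 to the face of the C5=C10 bond anti to the pseudoaxial C9 side chain, the reactive half-chair being the one that keeps the smaller C9 methyl near the plane of the C1–H bond (least A(1,3) strain); this preference is expected to be modest. The step needs the trienolate to cyclise faster than it C-acylates its own ester (ring contraction to a cyclopentene-1,3-dione) or loses the Z geometry, which the hindered surroundings of C1, the nearly aprotic medium and the low temperature of the opening are meant to secure.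

**Step 11**
Reactants: 20 methyl (1S,5S,6R,8aS)-5-{(3R)-5-[(tert-butyldimethylsilyl)oxy]-3-methylpentyl}-1,5,6-trimethyl-3-oxo-1,2,3,5,6,7,8,8a-octahydronaphthalene-1-carboxylate
Product: 21 methyl (1S,5S,6R,8aS)-5-[(3R)-5-hydroxy-3-methylpentyl]-1,5,6-trimethyl-3-oxo-1,2,3,5,6,7,8,8a-octahydronaphthalene-1-carboxylate
Conditions: HF·pyridine, pyridine, THF, 0 °C to rt
Reagents that add atoms: none
Why: Buffered fluoride cleavage of the primary silyl ether should leave the ester and the enone untouched and should not enolise the enone toward C5.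

**Compound list**

1 | (3R)-5-methoxy-3-methyl-5-oxopentanoic acid (methyl hydrogen (R)-3-methylglutarate) | OC(=O)C[C@@H](C)CC(=O)OC | starting material
2 | methyl (3R)-5-hydroxy-3-methylpentanoate | OCC[C@@H](C)CC(=O)OC | intermediate
3 | methyl (3S)-5-iodo-3-methylpentanoate | ICC[C@@H](C)CC(=O)OC | intermediate
4 | (3S)-5-iodo-3-methylpentan-1-ol | ICC[C@@H](C)CCO | intermediate
5 | tert-butyl{[(3S)-5-iodo-3-methylpentyl]oxy}dimethylsilane | ICC[C@@H](C)CCO[Si](C)(C)C(C)(C)C | intermediate
6 | 2-methylcyclohex-2-en-1-one | CC1=CCCCC1=O | starting material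
7 | dimethylaluminium (3R)-2,3-dimethylcyclohex-1-en-1-olate | C[C@@H]1CCCC(O[Al](C)C)=C1C | intermediate
8 | trimethyl{[(3R)-2,3-dimethylcyclohex-1-en-1-yl]oxy}silane | C[C@@H]1CCCC(O[Si](C)(C)C)=C1C | intermediate
9 | lithium (3R)-2,3-dimethylcyclohex-1-en-1-olate | C[C@@H]1CCCC([O-])=C1C.[Li+] | intermediate
10 | (2S,3R)-2-{(3R)-5-[(tert-butyldimethylsilyl)oxy]-3-methylpentyl}-2,3-dimethylcyclohexan-1-one | O=C1CCC[C@@H](C)[C@]1(C)CC[C@@H](C)CCO[Si](C)(C)C(C)(C)C | intermediate
11 | potassium (5R,6S)-6-{(3R)-5-[(tert-butyldimethylsilyl)oxy]-3-methylpentyl}-5,6-dimethylcyclohex-1-en-1-olate | [K+].[O-]C1=CCC[C@@H](C)[C@]1(C)CC[C@@H](C)CCO[Si](C)(C)C(C)(C)C | intermediate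
12 | (5R,6S)-6-{(3R)-5-[(tert-butyldimethylsilyl)oxy]-3-methylpentyl}-5,6-dimethylcyclohex-1-en-1-yl trifluoromethanesulfonate | O=S(=O)(OC1=CCC[C@@H](C)[C@]1(C)CC[C@@H](C)CCO[Si](C)(C)C(C)(C)C)C(F)(F)F | intermediate
13 | (5R,6S)-6-{(3R)-5-[(tert-butyldimethylsilyl)oxy]-3-methylpentyl}-5,6-dimethylcyclohex-1-ene-1-carbaldehyde | O=CC1=CCC[C@@H](C)[C@]1(C)CC[C@@H](C)CCO[Si](C)(C)C(C)(C)C | intermediate
14 | 3-methylfuran-2(5H)-one | CC1=CCOC1=O | starting material
15 | tert-butyldimethyl[(3-methylfuran-2-yl)oxy]silane | CC1=C(O[Si](C)(C)C(C)(C)C)OC=C1 | intermediate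
16 | silyl aldol adduct: 3-methylfuran-2(5H)-one carrying at C5 the CH(OTBS) group bonded to C1 of the ring-B cyclohexene of 13 (mixture of diastereomers at the two new centers) | CC1=CC(OC1=O)C(O[Si](C)(C)C(C)(C)C)C2=CCC[C@@H](C)[C@]2(C)CC[C@@H](C)CCO[Si](C)(C)C(C)(C)C | intermediate
17 | (5Z)-5-{[(5R,6S)-6-{(3R)-5-[(tert-butyldimethylsilyl)oxy]-3-methylpentyl}-5,6-dimethylcyclohex-1-en-1-yl]methylidene}-3-methylfuran-2(5H)-one | CC1=C/C(=C/C2=CCC[C@@H](C)[C@]2(C)CC[C@@H](C)CCO[Si](C)(C)C(C)(C)C)OC1=O | intermediate
18 | sodium (1E,3Z)-1-[(5R,6S)-6-{(3R)-5-[(tert-butyldimethylsilyl)oxy]-3-methylpentyl}-5,6-dimethylcyclohex-1-en-1-yl]-5-methoxy-4-methyl-5-oxopenta-1,3-dien-2-olate (the isomer that can cyclise; formed first as the 1Z enolate) | [Na+].COC(=O)/C(C)=C\C([O-])=C/C1=CCC[C@@H](C)[C@]1(C)CC[C@@H](C)CCO[Si](C)(C)C(C)(C)C | intermediate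
19 | sodium dienolate of 20 (O– on C2, double bonds C2=C3 and C1=C10; C4, C5, C8, C9, C13 as in 20) | [Na+].COC(=O)[C@@]1(C)C=C([O-])C=C2[C@@H]1CC[C@@H](C)[C@]2(C)CC[C@@H](C)CCO[Si](C)(C)C(C)(C)C | intermediate
20 | methyl (1S,5S,6R,8aS)-5-{(3R)-5-[(tert-butyldimethylsilyl)oxy]-3-methylpentyl}-1,5,6-trimethyl-3-oxo-1,2,3,5,6,7,8,8a-octahydronaphthalene-1-carboxylate | COC(=O)[C@@]1(C)CC(=O)C=C2[C@@H]1CC[C@@H](C)[C@]2(C)CC[C@@H](C)CCO[Si](C)(C)C(C)(C)C | intermediate
21 | methyl (1S,5S,6R,8aS)-5-[(3R)-5-hydroxy-3-methylpentyl]-1,5,6-trimethyl-3-oxo-1,2,3,5,6,7,8,8a-octahydronaphthalene-1-carboxylate (CNP0157174.1) | COC(=O)[C@@]1(C)CC(=O)C=C2[C@@H]1CC[C@@H](C)[C@]2(C)CC[C@@H](C)CCO | target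

**Step count**

Total step count: 11. Longest linear sequence: 9 (steps 1, 2, 3, 4, 6, 7, 8, 10, 11).

**Steps most likely to fail**

Step 10. The trienolate may C-acylate its own ester instead of cyclising, the Z geometry of the C3=C4 bond may be lost by reversible conjugate addition of methoxide, or the closure may show poor facial selectivity at C5. The fallback uses known reactions and runs the ring closure stepwise on a neutral silyl enol ether, which cannot C-acylate. It sets out from 13 and 15: the flask is worked up after the DBU stage and the ylidene butenolide 17 is isolated. One equivalent of NaOMe in THF/MeOH at –40 °C followed by AcOH should give the keto ester methyl (2Z)-5-[(5R,6S)-6-{(3R)-5-[(tert-butyldimethylsilyl)oxy]-3-methylpentyl}-5,6-dimethylcyclohex-1-en-1-yl]-2-methyl-4-oxopent-2-enoate F1. TBSOTf and Et3N in CH2Cl2 should convert it into the silyl trienol ether methyl (2Z)-4-[(tert-butyldimethylsilyl)oxy]-5-[(5R,6S)-6-{(3R)-5-[(tert-butyldimethylsilyl)oxy]-3-methylpentyl}-5,6-dimethylcyclohex-1-en-1-yl]-2-methylpenta-2,4-dienoate F2, of which only the 4E isomer can close and the 4Z isomer would be re-equilibrated. Heating in PhMe at 110 °C (thermal disrotatory 6π closure of a 2-silyloxyhexatriene) should give the tert-butyldimethylsilyl dienol ether of 20 F3. Brief treatment with 0.1 M HCl in THF at 0 °C should hydrolyse only the enol ether, and the route is rejoined at 20, where any C5 epimer would be separated.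

Step 6. The hindered tetrasubstituted enolate may react too slowly with the unactivated iodide, so that proton transfer scrambles the enolate regiochemistry or the diastereoselectivity falls. The fallback uses a reactive allylic electrophile and lets a catalyst set C13; it sets out from 8 and comes back at 10. Commercial tert-butyl(but-3-yn-1-yloxy)dimethylsilane is carbometalated (AlMe3, (C5H5)2ZrCl2, CH2Cl2; then paraformaldehyde) to the allylic alcohol (2E)-5-[(tert-butyldimethylsilyl)oxy]-3-methylpent-2-en-1-ol F4. CBr4 and PPh3 convert this into the bromide tert-butyl{[(3E)-5-bromo-3-methylpent-3-en-1-yl]oxy}dimethylsilane F5. The lithium enolate 9, made from 8 with MeLi as in step 6, is alkylated with this bromide, anti to the C8 methyl, to give the ketone (2S,3R)-2-{(2E)-5-[(tert-butyldimethylsilyl)oxy]-3-methylpent-2-en-1-yl}-2,3-dimethylcyclohexan-1-one F6. Hydrogenation of the trisubstituted alkene with a chiral iridium catalyst [Ir(C8H12)(L)][B(C6H3(CF3)2)4] (L = chiral pyridyl phosphinite, H2 50 bar, CH2Cl2) should set C13 as 3R and give 10.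

Step 8. Hydride transfer to the hindered vinylpalladium species may outrun CO insertion and give the simple alkene, or the catalyst may stall next to the quaternary C9. The fallback separates the carbonylation from the reduction; it sets out from 12 and comes back at 13. Methoxycarbonylation (Pd(OAc)2, 1,3-bis(diphenylphosphino)propane, CO, MeOH, Et3N, DMF, 60 °C) should give the ester methyl (5R,6S)-6-{(3R)-5-[(tert-butyldimethylsilyl)oxy]-3-methylpentyl}-5,6-dimethylcyclohex-1-ene-1-carboxylate F7. Reduction with i-Bu2AlH in CH2Cl2 at –78 °C gives the allylic alcohol [(5R,6S)-6-{(3R)-5-[(tert-butyldimethylsilyl)oxy]-3-methylpentyl}-5,6-dimethylcyclohex-1-en-1-yl]methanol F8, and MnO2 in CH2Cl2 oxidises it to 13.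

**Further compounds**

F1 | step 10 | methyl (2Z)-5-[(5R,6S)-6-{(3R)-5-[(tert-butyldimethylsilyl)oxy]-3-methylpentyl}-5,6-dimethylcyclohex-1-en-1-yl]-2-methyl-4-oxopent-2-enoate | COC(=O)/C(C)=C\C(=O)CC1=CCC[C@@H](C)[C@]1(C)CC[C@@H](C)CCO[Si](C)(C)C(C)(C)C
F2 | step 10 | methyl (2Z)-4-[(tert-butyldimethylsilyl)oxy]-5-[(5R,6S)-6-{(3R)-5-[(tert-butyldimethylsilyl)oxy]-3-methylpentyl}-5,6-dimethylcyclohex-1-en-1-yl]-2-methylpenta-2,4-dienoate (4E/4Z mixture) | COC(=O)/C(C)=C\C(O[Si](C)(C)C(C)(C)C)=CC1=CCC[C@@H](C)[C@]1(C)CC[C@@H](C)CCO[Si](C)(C)C(C)(C)C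
F3 | step 10 | tert-butyldimethylsilyl dienol ether of 20 (OTBS on C2, double bonds C2=C3 and C1=C10) | COC(=O)[C@@]1(C)C=C(O[Si](C)(C)C(C)(C)C)C=C2[C@@H]1CC[C@@H](C)[C@]2(C)CC[C@@H](C)CCO[Si](C)(C)C(C)(C)C
F4 | step 6 | (2E)-5-[(tert-butyldimethylsilyl)oxy]-3-methylpent-2-en-1-ol | OC/C=C(\C)CCO[Si](C)(C)C(C)(C)C
F5 | step 6 | tert-butyl{[(3E)-5-bromo-3-methylpent-3-en-1-yl]oxy}dimethylsilane | BrC/C=C(\C)CCO[Si](C)(C)C(C)(C)C
F6 | step 6 | (2S,3R)-2-{(2E)-5-[(tert-butyldimethylsilyl)oxy]-3-methylpent-2-en-1-yl}-2,3-dimethylcyclohexan-1-one | O=C1CCC[C@@H](C)[C@]1(C)C/C=C(\C)CCO[Si](C)(C)C(C)(C)C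
F7 | step 8 | methyl (5R,6S)-6-{(3R)-5-[(tert-butyldimethylsilyl)oxy]-3-methylpentyl}-5,6-dimethylcyclohex-1-ene-1-carboxylate | COC(=O)C1=CCC[C@@H](C)[C@]1(C)CC[C@@H](C)CCO[Si](C)(C)C(C)(C)C
F8 | step 8 | [(5R,6S)-6-{(3R)-5-[(tert-butyldimethylsilyl)oxy]-3-methylpentyl}-5,6-dimethylcyclohex-1-en-1-yl]methanol | OCC1=CCC[C@@H](C)[C@]1(C)CC[C@@H](C)CCO[Si](C)(C)C(C)(C)C
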